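The route rests on cutting the seven-membered ring of the daucane (C1 quaternary ring fusion, C5 ring-fusion CH, C6 aroyloxy carbon, C7=C8, C9 ketone) into a three-carbon unit C5–C6–C7 and a four-carbon unit C8–C9–C10–C1. An open-chain epoxy enolsilane carrying a 2-siloxydiene on the tether C2–C3–C4 undergoes an intramolecular (4+3) cycloaddition that forms C1–C5 and C7–C8 in one operation, closing both rings, turning the C4–C5 epoxide into the C4 carbinol with inversion at C5, and setting the quaternary C1. The step exploits the β-hydroxy ketone pattern C4–OH/C6=O across C5 and the C9 oxygen of the cycloheptane; C7=C8 is dehydrogenated later.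

Key step: step 13

Remark: atoms carry daucane numbers (cyclopentane C1–C5, cycloheptane C5–C10 and C1), also in the open-chain precursors; β is the face of the C1 methyl group.

Assumption: in step 6 (S)-Tol-BINAP is written as the ligand antipode expected to give the (6S)-lactone; should the facial sense be opposite, its mirror image is used and nothing else changes.

Step 1
Reactants: 1 3-methylbut-2-enal
Product: 2 (3S)-5-methylhex-4-en-3-ol
Conditions: Et2Zn, (−)-MIB (cat.), hexane/toluene, 0 °C; 1 M HCl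
Reagents that add atoms: diethylzinc, CC[Zn]CC
Why: Amino-alcohol-catalysed enantioselective 1,2-addition of a dialkylzinc to an enal gives one carbinol epimer, which only carries C9 at the alcohol level and is erased in step 11, so its sense is immaterial.

Step 2
Reactants: 2 (3S)-5-methylhex-4-en-3-ol
Product: 3 tert-butyl(dimethyl){[(3S)-5-methylhex-4-en-3-yl]oxy}silane
Conditions: t-BuMe2SiCl, imidazole, DMF, rt
Reagents that add atoms: tert-butyldimethylsilyl chloride, CC(C)(C)[Si](C)(C)Cl
Why: Standard silylation of a secondary allylic alcohol; no stereocentre is touched.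

Step 3
Reactants: 3 tert-butyl(dimethyl){[(3S)-5-methylhex-4-en-3-yl]oxy}silane
Product: 5 (2E,4S)-4-{[tert-butyl(dimethyl)silyl]oxy}-2-methylhex-2-enal, via allylic alcohol 4 (not isolated)
Conditions: SeO2 (0.5 equiv), t-BuOOH, salicylic acid (cat.), CH2Cl2, rt; then MnO2, CH2Cl2, rt
Reagents that add atoms: tert-butyl hydroperoxide, CC(C)(C)OO
Why: SeO2 allylic oxidation (ene reaction, then 2,3-sigmatropic shift) is selective for the (E)-methyl of the gem-dimethyl alkene, and MnO2 converges the allylic alcohol to the (E)-enal.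

Step 4
Reactants: 6 3-methylbutan-2-one; 7 triethyl phosphonoacetate
Product: 8 ethyl (2E)-3,4-dimethylpent-2-enoate
Conditions: NaH, THF, 0 → 65 °C; separation of the minor (Z)-isomer
Reagents that add atoms: none
Why: Horner–Wadsworth–Emmons olefination of a methyl ketone should give mainly the (E)-enoate with the ester trans to the isopropyl group.

Step 5
Reactants: 8 ethyl (2E)-3,4-dimethylpent-2-enoate
Product: 9 {[1-ethoxy-3-(propan-2-yl)buta-1,3-dien-1-yl]oxy}trimethylsilane
Conditions: LiN(iPr)2, DMPU, THF, −78 °C; Me3SiCl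
Reagents that add atoms: chlorotrimethylsilane, C[Si](C)(C)Cl
Why: γ-Deprotonation at the methyl cis to the ester and O-silylation give the silyl dienolate; the ketene acetal geometry is immaterial.

Step 6
Reactants: 5 (2E,4S)-4-{[tert-butyl(dimethyl)silyl]oxy}-2-methylhex-2-enal; 9 {[1-ethoxy-3-(propan-2-yl)buta-1,3-dien-1-yl]oxy}trimethylsilane
Product: 10 (6S)-6-[(2E,4S)-4-{[tert-butyl(dimethyl)silyl]oxy}hex-2-en-2-yl]-4-(propan-2-yl)-5,6-dihydro-2H-pyran-2-one
Conditions: Cu(OTf)2 (10 mol%), (S)-Tol-BINAP (11 mol%), Bu4N(Ph3SiF2) (20 mol%), THF, −78 → 0 °C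
Reagents that add atoms: none
Why: Copper fluoride–bisphosphine-catalysed vinylogous Mukaiyama aldol addition of the γ-carbon (C3) to the aldehyde through an s-cis copper dienolate, so that the aldolate lactonises directly with loss of EtOSiMe3; the ligand sets C2 by catalyst control and the ring fixes the C4=C5 geometry.

Step 7
Reactants: 10 (6S)-6-[(2E,4S)-4-{[tert-butyl(dimethyl)silyl]oxy}hex-2-en-2-yl]-4-(propan-2-yl)-5,6-dihydro-2H-pyran-2-one
Product: 11 (1R,4S,6S)-4-[(2E,4S)-4-{[tert-butyl(dimethyl)silyl]oxy}hex-2-en-2-yl]-6-(propan-2-yl)-3,7-dioxabicyclo[4.1.0]heptan-2-one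
Conditions: t-BuOOH (decane), DBU, CH2Cl2, 0 °C → rt
Reagents that add atoms: tert-butyl hydroperoxide, CC(C)(C)OO
Why: Weitz–Scheffer nucleophilic epoxidation, in which t-BuOO− adds to C4 axially and anti to the pseudo-equatorial alkenyl group on C2 (the usual anti selectivity of 6-substituted 5,6-dihydropyran-2-ones), sets C4 and the epoxide trans to the C2 side chain; the electron-rich side-chain alkene does not react.

Step 8
Reactants: 11 (1R,4S,6S)-4-[(2E,4S)-4-{[tert-butyl(dimethyl)silyl]oxy}hex-2-en-2-yl]-6-(propan-2-yl)-3,7-dioxabicyclo[4.1.0]heptan-2-one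
Product: 12 (3R,4S,6S,7E,9S)-9-{[tert-butyl(dimethyl)silyl]oxy}-3,4-epoxy-6-hydroxy-7-methyl-4-(propan-2-yl)undec-7-en-2-one (open-chain form of the lactol)
Conditions: MeLi (1.05 equiv), THF, −78 °C; AcOH, −78 °C
Reagents that add atoms: methyllithium, [Li]C
Why: Single addition of MeLi to the δ-lactone stops at the lithium hemiketal at −78 °C and gives the methyl ketone (C6, C7) on protonation; the epoxide and all stereocentres are untouched.

Step 9
Reactants: 12 (3R,4S,6S,7E,9S)-9-{[tert-butyl(dimethyl)silyl]oxy}-3,4-epoxy-6-hydroxy-7-methyl-4-(propan-2-yl)undec-7-en-2-one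
Product: 13 (3R,4S,6S,7E,9S)-9-{[tert-butyl(dimethyl)silyl]oxy}-3,4-epoxy-7-methyl-2-oxo-4-(propan-2-yl)undec-7-en-6-yl acetate
Conditions: Ac2O, pyridine, DMAP (cat.), CH2Cl2, 0 °C
Reagents that add atoms: acetic anhydride, CC(=O)OC(C)=O
Why: DMAP-catalysed acylation of the secondary alcohol of the open-chain tautomer installs the C2 acetate of the target.

Step 10
Reactants: 13 (3R,4S,6S,7E,9S)-9-{[tert-butyl(dimethyl)silyl]oxy}-3,4-epoxy-7-methyl-2-oxo-4-(propan-2-yl)undec-7-en-6-yl acetate
Product: 14 (3R,4S,6S,7E,9S)-3,4-epoxy-9-hydroxy-7-methyl-2-oxo-4-(propan-2-yl)undec-7-en-6-yl acetate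
Conditions: HF·pyridine, pyridine, THF, 0 °C → rt
Reagents that add atoms: none
Why: Buffered fluoride cleavage of the secondary silyl ether leaves the epoxy ketone and the acetate intact.

Step 11
Reactants: 14 (3R,4S,6S,7E,9S)-3,4-epoxy-9-hydroxy-7-methyl-2-oxo-4-(propan-2-yl)undec-7-en-6-yl acetate
Product: 15 (3R,4S,6S,7E)-3,4-epoxy-7-methyl-2,9-dioxo-4-(propan-2-yl)undec-7-en-6-yl acetate
Conditions: Dess–Martin periodinane, NaHCO3, CH2Cl2, 0 °C → rt
Reagents that add atoms: none
Why: Dess–Martin oxidation of the allylic alcohol gives the (E)-enone (C9) under neutral conditions and erases the auxiliary carbinol centre.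

Step 12
Reactants: 15 (3R,4S,6S,7E)-3,4-epoxy-7-methyl-2,9-dioxo-4-(propan-2-yl)undec-7-en-6-yl acetate
Product: 16 (3R,4S,6S,7E,9Z)-3,4-epoxy-7-methyl-4-(propan-2-yl)-2,9-bis[(triethylsilyl)oxy]undeca-1,7,9-trien-6-yl acetate
Conditions: Et3SiOTf (2.4 equiv), Et3N (4 equiv), CH2Cl2, −78 → −40 °C
Reagents that add atoms: triethylsilyl trifluoromethanesulfonate, CC[Si](CC)(CC)OS(=O)(=O)C(F)(F)F
Why: Soft enolisation gives the terminal enol silane of the methyl ketone (the epoxide C–H is not removed) and, by α′-deprotonation of the ethyl enone, the cross-conjugated 2-siloxydiene; no stereocentre is affected.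

Step 13
Reactants: 16 (3R,4S,6S,7E,9Z)-3,4-epoxy-7-methyl-4-(propan-2-yl)-2,9-bis[(triethylsilyl)oxy]undeca-1,7,9-trien-6-yl acetate
Product: 18 2β-acetoxy-4β-hydroxy-5αH-daucane-6,9-dione (C8 epimers), via bis-silyl cycloadduct 17 (not isolated)
Conditions: Et3SiOTf (0.2 equiv), CH2Cl2 (0.01 M), −78 °C; then pyridine, HF·pyridine, THF, 0 °C
Reagents that add atoms: none
Why: Et3Si+ silylates the epoxide oxygen and, with push from the C6 enol silane, the C5–O bond opens to a 2-siloxyallyl cation (C5–C6–C7) that is taken up across the termini C1 and C8 of the s-cis 2-siloxydiene in a concerted, asynchronous (4+3) cycloaddition, after which the C6 oxocarbenium ion hands Et3Si+ on and HF·pyridine unmasks the C4 alcohol and the C9 ketone. The closest known reaction type is the silyl-triflate-catalysed intramolecular (4+3) cycloaddition of epoxy enolsilanes with tethered dienes. The cyclopentane closes by 5-exo-tet attack of the diene terminus C1 on the epoxide carbon C5, and the cycloheptane closes by the second bond of the cycloaddition, the allyl-cation terminus C7 onto the diene terminus C8. C5 is set by inversion at the epoxide carbon (C1 enters anti to the leaving oxygen, leaving H-5 α), C4 keeps the configuration fixed in step 7, and the quaternary C1 follows from the extended transition state in which the siloxy-bearing carbons C6 and C9 point away from each other, which is the trans ring fusion and places the C1 methyl cis to the C2 acetate. C8 forms as a mixture of epimers that is erased in step 16. The step needs activation of the epoxide in preference to the allylic acetate and (4+3) in preference to (3+2) or open-chain capture; enol-silane assistance at C5, catalytic acid at −78 °C and high dilution are meant to secure this, and the C2–H lying in the diene plane (minimal allylic 1,3-strain) keeps the acetate on the face away from the tether.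

Step 14
Reactants: 18 2β-acetoxy-4β-hydroxy-5αH-daucane-6,9-dione (C8 epimers)
Product: 19 2β-acetoxy-4β,6α-dihydroxy-5αH-daucan-9-one (C8 epimers)
Conditions: Me4NBH(OAc)3 (5 equiv), MeCN/AcOH (1:1), −20 °C → rt
Reagents that add atoms: none
Why: Evans–Saksena hydroxyl-directed reduction, in which the C4 alcohol exchanges onto boron and hydride is delivered through a chair-like six-membered transition state to the β face of the C6 carbonyl (the face of the β C4–O bond), should give the 6α-alcohol while the C9 ketone, which has no neighbouring hydroxyl, is not reduced.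

Step 15
Reactants: 19 2β-acetoxy-4β,6α-dihydroxy-5αH-daucan-9-one (C8 epimers); 20 4-{[tert-butyl(dimethyl)silyl]oxy}benzoic acid
Product: 21 2β-acetoxy-6α-[4-(tert-butyldimethylsilyloxy)benzoyloxy]-4β-hydroxy-5αH-daucan-9-one (C8 epimers)
Conditions: 2,4,6-Cl3C6H2COCl, Et3N, THF, rt; then DMAP, toluene, rt
Reagents that add atoms: none
Why: Yamaguchi esterification through the mixed anhydride acylates the secondary C6 alcohol with retention, the tertiary C4 alcohol being too hindered to react.

Step 16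
Reactants: 21 2β-acetoxy-6α-[4-(tert-butyldimethylsilyloxy)benzoyloxy]-4β-hydroxy-5αH-daucan-9-one (C8 epimers)
Product: 22 2β-acetoxy-6α-[4-(tert-butyldimethylsilyloxy)benzoyloxy]-4β-hydroxy-5αH-dauc-7-en-9-one
Conditions: IBX (2.5 equiv), DMSO/fluorobenzene, 70 °C
Reagents that add atoms: none
Why: IBX dehydrogenation of the ketone through its enol can only introduce the C7=C8 double bond, because C10 has no β-hydrogen (C1 is quaternary), and both C8 epimers converge on the trisubstituted enone.

Step 17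
Reactants: 22 2β-acetoxy-6α-[4-(tert-butyldimethylsilyloxy)benzoyloxy]-4β-hydroxy-5αH-dauc-7-en-9-one
Product: 23 (1S,2S,4S,5R,6R)-2-acetoxy-4-hydroxy-6-(4-hydroxybenzoyloxy)dauc-7-en-9-one (CNP0087181.7)
Conditions: Bu4NF (1.1 equiv), AcOH (1.2 equiv), THF, 0 °C
Reagents that add atoms: none
Why: Fluoride cleavage of the aryl silyl ether, buffered with acetic acid so that the acetate, the benzoate and the γ-acyloxy enone survive.

Compound list

1 | 3-methylbut-2-enal | CC(C)=CC=O | starting material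
2 | (3S)-5-methylhex-4-en-3-ol | CC[C@H](O)C=C(C)C | intermediate
3 | tert-butyl(dimethyl){[(3S)-5-methylhex-4-en-3-yl]oxy}silane | CC[C@H](O[Si](C)(C)C(C)(C)C)C=C(C)C | intermediate
4 | (2E,4S)-4-{[tert-butyl(dimethyl)silyl]oxy}-2-methylhex-2-en-1-ol | CC[C@H](O[Si](C)(C)C(C)(C)C)/C=C(\C)CO | intermediate
5 | (2E,4S)-4-{[tert-butyl(dimethyl)silyl]oxy}-2-methylhex-2-enal | CC[C@H](O[Si](C)(C)C(C)(C)C)/C=C(\C)C=O | intermediate
6 | 3-methylbutan-2-one | CC(C)C(C)=O | starting material
7 | triethyl phosphonoacetate | CCOC(=O)CP(=O)(OCC)OCC | starting material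
8 | ethyl (2E)-3,4-dimethylpent-2-enoate | CCOC(=O)/C=C(\C)C(C)C | intermediate
9 | {[1-ethoxy-3-(propan-2-yl)buta-1,3-dien-1-yl]oxy}trimethylsilane (ketene acetal geometry not defined) | CCOC(O[Si](C)(C)C)=CC(=C)C(C)C | intermediate
10 | (6S)-6-[(2E,4S)-4-{[tert-butyl(dimethyl)silyl]oxy}hex-2-en-2-yl]-4-(propan-2-yl)-5,6-dihydro-2H-pyran-2-one | CC[C@H](O[Si](C)(C)C(C)(C)C)/C=C(\C)[C@@H]1CC(C(C)C)=CC(=O)O1 | intermediate
11 | (1R,4S,6S)-4-[(2E,4S)-4-{[tert-butyl(dimethyl)silyl]oxy}hex-2-en-2-yl]-6-(propan-2-yl)-3,7-dioxabicyclo[4.1.0]heptan-2-one | CC[C@H](O[Si](C)(C)C(C)(C)C)/C=C(\C)[C@@H]1C[C@@]2(C(C)C)O[C@H]2C(=O)O1 | intermediate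
12 | (3R,4S,6S,7E,9S)-9-{[tert-butyl(dimethyl)silyl]oxy}-3,4-epoxy-6-hydroxy-7-methyl-4-(propan-2-yl)undec-7-en-2-one | CC[C@H](O[Si](C)(C)C(C)(C)C)/C=C(\C)[C@@H](O)C[C@@]1(C(C)C)O[C@H]1C(C)=O | intermediate
13 | (3R,4S,6S,7E,9S)-9-{[tert-butyl(dimethyl)silyl]oxy}-3,4-epoxy-7-methyl-2-oxo-4-(propan-2-yl)undec-7-en-6-yl acetate | CC[C@H](O[Si](C)(C)C(C)(C)C)/C=C(\C)[C@@H](OC(C)=O)C[C@@]1(C(C)C)O[C@H]1C(C)=O | intermediate
14 | (3R,4S,6S,7E,9S)-3,4-epoxy-9-hydroxy-7-methyl-2-oxo-4-(propan-2-yl)undec-7-en-6-yl acetate | CC[C@H](O)/C=C(\C)[C@@H](OC(C)=O)C[C@@]1(C(C)C)O[C@H]1C(C)=O | intermediate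
15 | (3R,4S,6S,7E)-3,4-epoxy-7-methyl-2,9-dioxo-4-(propan-2-yl)undec-7-en-6-yl acetate | CCC(=O)/C=C(\C)[C@@H](OC(C)=O)C[C@@]1(C(C)C)O[C@H]1C(C)=O | intermediate
16 | (3R,4S,6S,7E,9Z)-3,4-epoxy-7-methyl-4-(propan-2-yl)-2,9-bis[(triethylsilyl)oxy]undeca-1,7,9-trien-6-yl acetate | C/C=C(O[Si](CC)(CC)CC)/C=C(\C)[C@@H](OC(C)=O)C[C@@]1(C(C)C)O[C@H]1C(=C)O[Si](CC)(CC)CC | intermediate
17 | 2β-acetoxy-4β,9-bis(triethylsilyloxy)-5αH-dauc-9-en-6-one (C8 epimers) | CC(=O)O[C@H]1C[C@](O[Si](CC)(CC)CC)(C(C)C)[C@H]2C(=O)CC(C)C(O[Si](CC)(CC)CC)=C[C@]12C | intermediate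
18 | 2β-acetoxy-4β-hydroxy-5αH-daucane-6,9-dione (C8 epimers) | CC(=O)O[C@H]1C[C@](O)(C(C)C)[C@H]2C(=O)CC(C)C(=O)C[C@]12C | intermediate
19 | 2β-acetoxy-4β,6α-dihydroxy-5αH-daucan-9-one (C8 epimers) | CC(=O)O[C@H]1C[C@](O)(C(C)C)[C@H]2[C@H](O)CC(C)C(=O)C[C@]12C | intermediate
20 | 4-{[tert-butyl(dimethyl)silyl]oxy}benzoic acid | CC(C)(C)[Si](C)(C)Oc1ccc(cc1)C(O)=O | starting material
21 | 2β-acetoxy-6α-[4-(tert-butyldimethylsilyloxy)benzoyloxy]-4β-hydroxy-5αH-daucan-9-one (C8 epimers) | CC(=O)O[C@H]1C[C@](O)(C(C)C)[C@H]2[C@H](OC(=O)c3ccc(O[Si](C)(C)C(C)(C)C)cc3)CC(C)C(=O)C[C@]12C | intermediate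
22 | 2β-acetoxy-6α-[4-(tert-butyldimethylsilyloxy)benzoyloxy]-4β-hydroxy-5αH-dauc-7-en-9-one | CC(=O)O[C@H]1C[C@](O)(C(C)C)[C@H]2[C@H](OC(=O)c3ccc(O[Si](C)(C)C(C)(C)C)cc3)C=C(C)C(=O)C[C@]12C | intermediate
23 | (1S,2S,4S,5R,6R)-2-acetoxy-4-hydroxy-6-(4-hydroxybenzoyloxy)dauc-7-en-9-one, i.e. 2β-acetoxy-4β-hydroxy-6α-(4-hydroxybenzoyloxy)-5αH-dauc-7-en-9-one | CC(=O)O[C@H]1C[C@](O)(C(C)C)[C@H]2[C@H](OC(=O)c3ccc(O)cc3)C=C(C)C(=O)C[C@]12C | target

Total step count: 17. Longest linear sequence: 15 steps (steps 1–3 and 6–17; steps 4–5 make the side fragment 9).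

Steps most likely to fail

Step 13 (key cycloaddition). After the C1–C5 bond has formed, the diene-derived siloxyallyl cation may close onto C10 instead of C8 (a 3+2 capture) or lose a proton. The allylic C2 acetate may ionise or take part in epoxide opening. The preference for the extended transition state may also be too small, which would show as poor facial selectivity at C1. Fallback: the two bonds are made in separate operations with reversed polarity at C5, setting out from 15 and returning at 18. SmI2 (2.2 equiv, THF, −78 °C, no proton source) cleaves the α,β-epoxy ketone reductively; the resulting trivalent samarium enolate of the C4 aldol is expected to add 5-exo-trig to the enone carbon C1. This should give 3-acetyl-4-hydroxy-2-methyl-2-(2-oxobutyl)-4-(propan-2-yl)cyclopentyl acetate F1, in which C5 can equilibrate to the trans arrangement. Me3SiOTf/Et3N converts F1 into the tris(trimethylsilyl) derivative F2 (enol silanes at C6/C7 and C8/C9, silyl ether at C4). Intramolecular oxidative coupling of the two enol silanes with (NH4)2Ce(NO3)6/NaHCO3 in MeCN at −30 °C, followed by dilute HCl work-up, forms C7–C8 and gives 18.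

Step 14 (directed reduction). Hydride may be delivered from both faces of C6 if the boron chelate is not formed cleanly at the tertiary alcohol. The β-hydroxy ketone may undergo retro-aldol cleavage or C5 epimerisation before reduction. The 6α-alcohol may also be tied up as a transannular hemiketal with C9. Fallback: substrate-controlled reduction followed by inversion, setting out from 17 (isolated by omitting the HF work-up of step 13) and returning at 21. NaBH4 (EtOH/THF, −20 °C) should attack C6 from the α face, anti to the C1 methyl, giving 2β-acetoxy-4β,9-bis(triethylsilyloxy)-5αH-dauc-9-en-6β-ol F3. Mitsunobu esterification with acid 20 (PPh3, DIAD, toluene, 0 °C → rt) inverts C6 to the 6α-aroyloxy bis-silyl compound F4. Brief HF·pyridine treatment then removes both triethylsilyl groups, leaves the aryl silyl ether, and gives 21.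

Step 16 (dehydrogenation). Conversion may stall, dehydrogenation may go into the C8 methyl group (exocyclic enone), or the aryl silyl ether and tertiary alcohol may degrade in hot DMSO. Fallback: halogenation–elimination, setting out from 21 and returning at 22. PhNMe3Br3 (THF, 0 °C) brominates the more substituted enol at C8 to give 2β-acetoxy-8-bromo-6α-[4-(tert-butyldimethylsilyloxy)benzoyloxy]-4β-hydroxy-5αH-daucan-9-one F5. Dehydrobromination with Li2CO3/LiBr in DMF at 100 °C gives the conjugated enone 22.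

Further compounds

F1 | step 13 | 3-acetyl-4-hydroxy-2-methyl-2-(2-oxobutyl)-4-(propan-2-yl)cyclopentyl acetate (2β-acetoxy-4β-hydroxy-7,8-seco-daucane-6,9-dione) | CC(=O)O[C@H]1C[C@](O)(C(C)C)[C@@H](C(C)=O)[C@]1(C)CC(=O)CC
F2 | step 13 | tris(trimethylsilyl) derivative of F1 (C6 and C9 enol silanes, C4 silyl ether) | CC(=O)O[C@H]1C[C@](O[Si](C)(C)C)(C(C)C)[C@@H](C(=C)O[Si](C)(C)C)[C@]1(C)CC(O[Si](C)(C)C)=CC
F3 | step 14 | 2β-acetoxy-4β,9-bis(triethylsilyloxy)-5αH-dauc-9-en-6β-ol (C8 epimers) | CC(=O)O[C@H]1C[C@](O[Si](CC)(CC)CC)(C(C)C)[C@H]2[C@@H](O)CC(C)C(O[Si](CC)(CC)CC)=C[C@]12C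
F4 | step 14 | 2β-acetoxy-6α-[4-(tert-butyldimethylsilyloxy)benzoyloxy]-4β,9-bis(triethylsilyloxy)-5αH-dauc-9-ene (C8 epimers) | CC(=O)O[C@H]1C[C@](O[Si](CC)(CC)CC)(C(C)C)[C@H]2[C@H](OC(=O)c3ccc(O[Si](C)(C)C(C)(C)C)cc3)CC(C)C(O[Si](CC)(CC)CC)=C[C@]12C
F5 | step 16 | 2β-acetoxy-8-bromo-6α-[4-(tert-butyldimethylsilyloxy)benzoyloxy]-4β-hydroxy-5αH-daucan-9-one | CC(=O)O[C@H]1C[C@](O)(C(C)C)[C@H]2[C@H](OC(=O)c3ccc(O[Si](C)(C)C(C)(C)C)cc3)CC(C)(Br)C(=O)C[C@]12C
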